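**Assumption:** the target (3,5,7,3',5'-pentahydroxy-8,4'-dimethoxyflavone, C17H14O9) has no stereocentre, so no enantioselective step is needed. The only stereo-element on the route is the E-alkene of the chalcone, and it is consumed in ring closure.

## Retrosynthetic overview
1. The target comes from neutral global hydrogenolysis of the 5,7,3',5'-tetra-O-benzyl flavonol, whose 3-OH comes from epoxidation of the C2=C3 bond of the matching flavone.
2. Ring C is the only ring built and is formed last, by oxidative oxa-Michael cyclisation of a 2'-hydroxychalcone. That chalcone has a single free phenol next to the OMe, which fixes the 8-OMe pattern.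
3. The key C–C bond (Cα–Cβ) comes from an intermolecular Claisen–Schmidt aldol condensation of the A-ring acetophenone with the B-ring aldehyde.
4. Rings A and B both come from methyl gallate via methyl 4-O-methylgallate. For ring B: benzylation, reduction, oxidation.
5. For ring A: MOM protection, CO2Me→CHO, Baeyer–Villiger CHO→OH, and O-benzylation give a symmetric arene. Bromination, lithiation and acetylation, MOM removal and chelation-controlled 4-O-benzylation follow.

## Route

**Step 1**
Reactants: 1 methyl gallate (methyl 3,4,5-trihydroxybenzoate)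
Product: 2 methyl 3,5-dihydroxy-4-methoxybenzoate
Conditions: MeI (1.05 equiv), Li2CO3 (1.2 equiv), DMF, N2, 50 °C
Reagents that add atoms: iodomethane, CI
Why: The 4-OH para to the ester is the most acidic phenol, so the weak base ionises only that one and one equivalent of MeI gives a regioselective Williamson etherification.

**Step 2**
Reactants: 2 methyl 3,5-dihydroxy-4-methoxybenzoate
Product: 3 methyl 3,5-bis(benzyloxy)-4-methoxybenzoate
Conditions: BnBr (2.4 equiv), K2CO3, DMF, 60 °C
Reagents that add atoms: benzyl bromide, BrCc1ccccc1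
Why: This is an exhaustive Williamson etherification of the two remaining equivalent phenols, and nothing else in the molecule can be alkylated.

**Step 3**
Reactants: 3 methyl 3,5-bis(benzyloxy)-4-methoxybenzoate
Product: 4 [3,5-bis(benzyloxy)-4-methoxyphenyl]methanol
Conditions: LiAlH4, THF, 0 °C to rt; Fieser work-up
Reagents that add atoms: none
Why: Hydride reduction of the ester gives the primary alcohol, and aryl benzyl and methyl ethers are inert to LiAlH4.

**Step 4**
Reactants: 4 [3,5-bis(benzyloxy)-4-methoxyphenyl]methanol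
Product: 5 3,5-bis(benzyloxy)-4-methoxybenzaldehyde
Conditions: activated MnO2 (excess), CH2Cl2, rt
Reagents that add atoms: none
Why: MnO2 oxidation of an electron-rich benzylic alcohol stops cleanly at the aldehyde.

**Step 5**
Reactants: 2 methyl 3,5-dihydroxy-4-methoxybenzoate
Product: 6 methyl 4-methoxy-3,5-bis(methoxymethoxy)benzoate
Conditions: MOMCl (3 equiv), i-Pr2NEt (4 equiv), CH2Cl2, 0 °C to rt
Reagents that add atoms: chloromethyl methyl ether, COCCl
Why: MOM acetal protection of both phenols gives groups that survive hydride, peracid, base and organolithium and are orthogonal to benzyl.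

**Step 6**
Reactants: 6 methyl 4-methoxy-3,5-bis(methoxymethoxy)benzoate
Product: 7 [4-methoxy-3,5-bis(methoxymethoxy)phenyl]methanol
Conditions: LiAlH4, THF, 0 °C to rt; Fieser work-up
Reagents that add atoms: none
Why: This is a hydride reduction of the ester, and MOM acetals are stable to LiAlH4 and to the basic work-up.

**Step 7**
Reactants: 7 [4-methoxy-3,5-bis(methoxymethoxy)phenyl]methanol
Product: 8 4-methoxy-3,5-bis(methoxymethoxy)benzaldehyde
Conditions: activated MnO2 (excess), CH2Cl2, rt
Reagents that add atoms: none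
Why: This neutral MnO2 benzylic oxidation leaves the acid-labile MOM groups untouched.

**Step 8**
Reactants: 8 4-methoxy-3,5-bis(methoxymethoxy)benzaldehyde
Product: 10 4-methoxy-3,5-bis(methoxymethoxy)phenol, via aryl formate 9 (not isolated)
Conditions: mCPBA (1.5 equiv), CH2Cl2, 0 °C to rt; wash (Na2S2O3, NaHCO3); then cat. K2CO3, MeOH, rt
Reagents that add atoms: mCPBA, OOC(=O)c1cccc(Cl)c1
Why: In this Baeyer–Villiger oxidation the 3,4,5-trialkoxyaryl group migrates in preference to hydrogen, and mild methanolysis of the formate frees the phenol.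

**Step 9**
Reactants: 10 4-methoxy-3,5-bis(methoxymethoxy)phenol
Product: 11 5-(benzyloxy)-2-methoxy-1,3-bis(methoxymethoxy)benzene
Conditions: BnBr (1.2 equiv), K2CO3, DMF, N2, rt to 50 °C
Reagents that add atoms: benzyl bromide, BrCc1ccccc1
Why: This Williamson etherification puts benzyl on the future O-5 and gives a symmetric arene whose two ring C–H positions are equivalent.

**Step 10**
Reactants: 11 5-(benzyloxy)-2-methoxy-1,3-bis(methoxymethoxy)benzene
Product: 12 1-(benzyloxy)-2-bromo-4-methoxy-3,5-bis(methoxymethoxy)benzene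
Conditions: NBS (1.0 equiv), MeCN, −10 to 0 °C, dark
Reagents that add atoms: N-bromosuccinimide, O=C1CCC(=O)N1Br
Why: In this electrophilic aromatic bromination of a tetra-alkoxyarene the symmetry allows only one monobromide, and the unactivated benzyl ring does not compete.

**Step 11**
Reactants: 12 1-(benzyloxy)-2-bromo-4-methoxy-3,5-bis(methoxymethoxy)benzene
Product: 14 1-[6-(benzyloxy)-3-methoxy-2,4-bis(methoxymethoxy)phenyl]ethan-1-one, via aryllithium 13 (not isolated)
Conditions: n-BuLi (1.05 equiv), THF, −78 °C, 20 min; MeC(O)N(OMe)Me (1.5 equiv), −78 to 0 °C; H2O quench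
Reagents that add atoms: N-methoxy-N-methylacetamide, CON(C)C(C)=O
Why: Fast bromine–lithium exchange gives an OMOM-chelated aryllithium, and the Weinreb ketone synthesis stops at the methyl ketone without any acid that could disturb the ethers.

**Step 12**
Reactants: 14 1-[6-(benzyloxy)-3-methoxy-2,4-bis(methoxymethoxy)phenyl]ethan-1-one
Product: 15 1-[6-(benzyloxy)-2,4-dihydroxy-3-methoxyphenyl]ethan-1-one
Conditions: cat. conc. HCl, MeOH, 50 °C
Reagents that add atoms: none
Why: Acid-catalysed acetal exchange with methanol removes both MOM groups, while aryl benzyl and methyl ethers are stable to dilute methanolic HCl.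

**Step 13**
Reactants: 15 1-[6-(benzyloxy)-2,4-dihydroxy-3-methoxyphenyl]ethan-1-one
Product: 16 1-[4,6-bis(benzyloxy)-2-hydroxy-3-methoxyphenyl]ethan-1-one
Conditions: BnBr (1.05 equiv), K2CO3 (1.2 equiv), acetone, reflux
Reagents that add atoms: benzyl bromide, BrCc1ccccc1
Why: In this chelation-controlled Williamson etherification the 2-OH is tied up in a hydrogen bond to the ketone, so only the free and more acidic 4-OH is benzylated.

**Step 14 (key C–C bond)**
Reactants: 16 1-[4,6-bis(benzyloxy)-2-hydroxy-3-methoxyphenyl]ethan-1-one; 5 3,5-bis(benzyloxy)-4-methoxybenzaldehyde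
Product: 18 (E)-1-[4,6-bis(benzyloxy)-2-hydroxy-3-methoxyphenyl]-3-[3,5-bis(benzyloxy)-4-methoxyphenyl]prop-2-en-1-one, via aldol adduct 17 (not isolated)
Conditions: 50% aq KOH (excess), EtOH/THF, rt, 24–48 h; then dilute HCl to pH 5
Reagents that add atoms: none
Why: In this Claisen–Schmidt crossed aldol condensation only the ketone can enolise and only the aldehyde is a good acceptor, and E1cB dehydration gives the conjugated, thermodynamically favoured E-chalcone.

**Step 15**
Reactants: 18 the (E)-chalcone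
Product: 20 5,7-bis(benzyloxy)-2-[3,5-bis(benzyloxy)-4-methoxyphenyl]-8-methoxy-4H-chromen-4-one, via flavanone 19 (not isolated)
Conditions: I2 (0.1–0.2 equiv), DMSO, 130 °C, 2–4 h; aq Na2S2O3 work-up
Reagents that add atoms: none
Why: This is an oxa-Michael ring closure through the only free phenol followed by α-iodination and HI loss, with DMSO re-oxidising HI, so ring C forms with OMe fixed at C-8.

**Step 16**
Reactants: 20 the tetra-O-benzyl flavone
Product: 22 5,7-bis(benzyloxy)-2-[3,5-bis(benzyloxy)-4-methoxyphenyl]-3-hydroxy-8-methoxy-4H-chromen-4-one, via flavone epoxide 21 (not isolated)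
Conditions: DMDO (ca. 0.07 M in acetone, 2–3 equiv), CH2Cl2, 0 °C to rt; then cat. p-TsOH·H2O, CH2Cl2, rt
Reagents that add atoms: dimethyldioxirane, CC1(C)OO1
Why: Neutral dioxirane epoxidation of the enol-ether-like C2=C3 bond is followed by acid-catalysed epoxide opening and proton loss, which restores the aromatic pyranone as the 3-hydroxyflavone.

**Step 17**
Reactants: 22 the tetra-O-benzyl flavonol
Product: 23 3,5,7-trihydroxy-2-(3,5-dihydroxy-4-methoxyphenyl)-8-methoxy-4H-chromen-4-one (target)
Conditions: H2 (1 atm), 10% Pd/C, THF/MeOH 1:1, rt; filter under N2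
Reagents that add atoms: none
Why: Catalytic hydrogenolysis cleaves all four benzyl ethers under neutral conditions, so both methyl ethers stay in place and no acid-driven Wessely–Moser 8→6 isomerisation can occur.

## Compound list
1 | methyl gallate | COC(=O)c1cc(O)c(O)c(O)c1 | starting material
2 | methyl 3,5-dihydroxy-4-methoxybenzoate | COC(=O)c1cc(O)c(OC)c(O)c1 | intermediate
3 | methyl 3,5-bis(benzyloxy)-4-methoxybenzoate | COC(=O)c1cc(OCc2ccccc2)c(OC)c(OCc2ccccc2)c1 | intermediate
4 | [3,5-bis(benzyloxy)-4-methoxyphenyl]methanol | OCc1cc(OCc2ccccc2)c(OC)c(OCc2ccccc2)c1 | intermediate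
5 | 3,5-bis(benzyloxy)-4-methoxybenzaldehyde | O=Cc1cc(OCc2ccccc2)c(OC)c(OCc2ccccc2)c1 | intermediate
6 | methyl 4-methoxy-3,5-bis(methoxymethoxy)benzoate | COC(=O)c1cc(OCOC)c(OC)c(OCOC)c1 | intermediate
7 | [4-methoxy-3,5-bis(methoxymethoxy)phenyl]methanol | OCc1cc(OCOC)c(OC)c(OCOC)c1 | intermediate
8 | 4-methoxy-3,5-bis(methoxymethoxy)benzaldehyde | O=Cc1cc(OCOC)c(OC)c(OCOC)c1 | intermediate
9 | 4-methoxy-3,5-bis(methoxymethoxy)phenyl formate (not isolated) | O=COc1cc(OCOC)c(OC)c(OCOC)c1 | intermediate
10 | 4-methoxy-3,5-bis(methoxymethoxy)phenol | Oc1cc(OCOC)c(OC)c(OCOC)c1 | intermediate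
11 | 5-(benzyloxy)-2-methoxy-1,3-bis(methoxymethoxy)benzene | COCOc1cc(OCc2ccccc2)cc(OCOC)c1OC | intermediate
12 | 1-(benzyloxy)-2-bromo-4-methoxy-3,5-bis(methoxymethoxy)benzene | COCOc1cc(OCc2ccccc2)c(Br)c(OCOC)c1OC | intermediate
13 | [6-(benzyloxy)-3-methoxy-2,4-bis(methoxymethoxy)phenyl]lithium (not isolated) | COCOc1cc(OCc2ccccc2)c([Li])c(OCOC)c1OC | intermediate
14 | 1-[6-(benzyloxy)-3-methoxy-2,4-bis(methoxymethoxy)phenyl]ethan-1-one | COCOc1cc(OCc2ccccc2)c(C(C)=O)c(OCOC)c1OC | intermediate
15 | 1-[6-(benzyloxy)-2,4-dihydroxy-3-methoxyphenyl]ethan-1-one | CC(=O)c1c(O)c(OC)c(O)cc1OCc1ccccc1 | intermediate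
16 | 1-[4,6-bis(benzyloxy)-2-hydroxy-3-methoxyphenyl]ethan-1-one | CC(=O)c1c(O)c(OC)c(OCc2ccccc2)cc1OCc1ccccc1 | intermediate
17 | 1-[4,6-bis(benzyloxy)-2-hydroxy-3-methoxyphenyl]-3-[3,5-bis(benzyloxy)-4-methoxyphenyl]-3-hydroxypropan-1-one (racemic, not isolated) | O=C(CC(O)c1cc(OCc2ccccc2)c(OC)c(OCc2ccccc2)c1)c1c(O)c(OC)c(OCc2ccccc2)cc1OCc1ccccc1 | intermediate
18 | (E)-1-[4,6-bis(benzyloxy)-2-hydroxy-3-methoxyphenyl]-3-[3,5-bis(benzyloxy)-4-methoxyphenyl]prop-2-en-1-one | O=C(/C=C/c1cc(OCc2ccccc2)c(OC)c(OCc2ccccc2)c1)c1c(O)c(OC)c(OCc2ccccc2)cc1OCc1ccccc1 | intermediate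
19 | 5,7-bis(benzyloxy)-2-[3,5-bis(benzyloxy)-4-methoxyphenyl]-8-methoxychroman-4-one (racemic, not isolated) | O=C1CC(c2cc(OCc3ccccc3)c(OC)c(OCc3ccccc3)c2)Oc2c(OC)c(OCc3ccccc3)cc(OCc3ccccc3)c21 | intermediate
20 | 5,7-bis(benzyloxy)-2-[3,5-bis(benzyloxy)-4-methoxyphenyl]-8-methoxy-4H-chromen-4-one | O=c1cc(-c2cc(OCc3ccccc3)c(OC)c(OCc3ccccc3)c2)oc2c(OC)c(OCc3ccccc3)cc(OCc3ccccc3)c12 | intermediate
21 | 2,3-epoxide of flavone 20 (racemic, not isolated) | O=C1C2OC2(c2cc(OCc3ccccc3)c(OC)c(OCc3ccccc3)c2)Oc2c(OC)c(OCc3ccccc3)cc(OCc3ccccc3)c21 | intermediate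
22 | 5,7-bis(benzyloxy)-2-[3,5-bis(benzyloxy)-4-methoxyphenyl]-3-hydroxy-8-methoxy-4H-chromen-4-one | O=c1c(O)c(-c2cc(OCc3ccccc3)c(OC)c(OCc3ccccc3)c2)oc2c(OC)c(OCc3ccccc3)cc(OCc3ccccc3)c12 | intermediate
23 | 3,5,7-trihydroxy-2-(3,5-dihydroxy-4-methoxyphenyl)-8-methoxy-4H-chromen-4-one (achiral) | COc1c(O)cc(-c2oc3c(OC)c(O)cc(O)c3c(=O)c2O)cc1O | target

## Summary
Total step count: 17.
Longest linear sequence: 14 steps (steps 1 and 5–17). The B-ring branch (steps 2–4) joins at step 14.

## Three steps most likely to fail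

**Step 1 (over-methylation or methylation at O-3).** The fallback sets out from 1 and comes back at 2.
- Peracetylate 1 with Ac2O/pyridine to methyl 3,4,5-triacetoxybenzoate F1.
- Heat F1 with MeI and K2CO3 in acetone. Only the 4-acetate, para to the ester and the best phenoxide leaving group, is cleaved. The phenoxide is methylated in situ to give methyl 3,5-diacetoxy-4-methoxybenzoate F2.
- Methanolysis with catalytic K2CO3 in MeOH then gives 2.
- Selectivity here rests on differential ester lability rather than on titrating one phenol out of three.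

**Step 11 (a hindered, doubly ortho-substituted aryllithium may deprotonate the enolisable Weinreb amide instead of adding to it).** The fallback sets out from 11 and comes back at 15, bypassing 12–14.
- Remove the MOM groups first (cat. HCl, MeOH) to give 5-(benzyloxy)-2-methoxybenzene-1,3-diol F3.
- Run a Hoesch acylation (MeCN, ZnCl2, dry HCl, Et2O, 0 °C). It can only attack one of the two equivalent ring positions, and the product precipitates as 1-[6-(benzyloxy)-2,4-dihydroxy-3-methoxyphenyl]ethan-1-imine hydrochloride F4.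
- Brief heating of F4 in water hydrolyses it to 15.

**Step 16 (sluggish epoxidation, or DMDO attack on the electron-rich rings or the benzylic C–H bonds).** The fallback sets out from 20 and comes back at 22.
- Deprotonate C-3 with LDA (THF, −78 °C) to give the 3-lithioflavone F5.
- Trap with B(OMe)3 to give the dimethyl flavon-3-ylboronate F6.
- Oxidise the C–B bond with H2O2/AcOH to give 22.
- The oxygen is thus introduced by an anionic borylation–oxidation instead of an electrophilic oxidant.

## Further compounds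
F1 | step 1 | methyl 3,4,5-triacetoxybenzoate | COC(=O)c1cc(OC(C)=O)c(OC(C)=O)c(OC(C)=O)c1
F2 | step 1 | methyl 3,5-diacetoxy-4-methoxybenzoate | COC(=O)c1cc(OC(C)=O)c(OC)c(OC(C)=O)c1
F3 | step 11 | 5-(benzyloxy)-2-methoxybenzene-1,3-diol | COc1c(O)cc(OCc2ccccc2)cc1O
F4 | step 11 | 1-[6-(benzyloxy)-2,4-dihydroxy-3-methoxyphenyl]ethan-1-imine hydrochloride | CC(=N)c1c(O)c(OC)c(O)cc1OCc1ccccc1.Cl
F5 | step 16 | 3-lithio derivative of flavone 20 | [Li]c1c(-c2cc(OCc3ccccc3)c(OC)c(OCc3ccccc3)c2)oc2c(OC)c(OCc3ccccc3)cc(OCc3ccccc3)c2c1=O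
F6 | step 16 | dimethyl {5,7-bis(benzyloxy)-2-[3,5-bis(benzyloxy)-4-methoxyphenyl]-8-methoxy-4-oxo-4H-chromen-3-yl}boronate | COB(OC)c1c(-c2cc(OCc3ccccc3)c(OC)c(OCc3ccccc3)c2)oc2c(OC)c(OCc3ccccc3)cc(OCc3ccccc3)c2c1=O
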